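**Plan**

- Retrosynthesis (germacrane numbering): the C15 acetate is removed; the O–C6 and C15–O bonds are cut together as a 1,4-dioxygenation of a ring diene C6=C5–C4=C15; then C5=C6 (ring-closing metathesis), the C8 ester, C7–C8 (allylation) and C1=C10 (Horner–Wadsworth–Emmons) are cut.
- Enabling feature: the lactone oxygen on C6 and the hydroxyl on C15 flank the C4=C5 double bond of the ten-membered ring (O–C6–C5=C4–C15–O), and C6 is γ to the C12 carboxyl. A ring diene C6=C5–C4=C15 carrying the free acid can therefore close the five-membered lactone ring, move the double bond to C4=C5 and oxygenate C15 in one palladium-catalysed oxidation.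
- Forward: myrcene gives the C1–C5/C15 diene aldehyde; olefination with a C8–C10/C14 phosphonate sets C1=C10; a chromium-catalysed allylation with a C6/C7/C11–C13 dienyl bromide joins C7–C8; metathesis closes the ten-membered ring as a (Z,Z)-cyclodeca-1,6-diene; the lactone ring is closed in the penultimate step.
- Stereochemistry: C7 and C8 come from the catalyst-controlled syn-allylation (chiral chromium complex, (Z)-allyl reagent); C6 comes from C7 through allylic strain in the key step; the C1=C10 geometry comes from the olefination and the C4=C5 geometry from the ring.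

Key step: step 17

Numbering: germacrane numbering of the target (ring C1–C10, acrylate unit C11–C13, C14 on C10, C15 on C4) is used for all intermediates.

Assumption: the chiral chromium catalyst of step 12 is taken to deliver the allyl group to the si face of aldehyde 11 with the (S,S)-ligand; if the sense is the opposite, the (R,R)-ligand is used.

**Route**

Step 1
Reactants: 1 myrcene
Product: 2 6,7-epoxymyrcene (racemic)
Conditions: mCPBA (1.0 equiv), NaHCO3, CH2Cl2, 0 °C
Reagents that add atoms: mCPBA, OOC(=O)c1cccc(Cl)c1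
Why: Prilezhaev epoxidation should take the electron-rich trisubstituted alkene before the conjugated diene, and the new stereocentre is destroyed in step 2.

Step 2
Reactants: 2 6,7-epoxymyrcene
Product: 3 4-methylidenehex-5-enal
Conditions: H5IO6, THF–H2O, 0 °C to rt
Reagents that add atoms: none
Why: Periodic acid opens the epoxide to the glycol and cleaves it (Malaprade glycol cleavage), giving the aldehyde, whose oxygen is the former epoxide oxygen, and acetone.

Step 3
Reactants: 4 triethyl phosphonoacetate; 5 tert-butyl(2-iodoethoxy)dimethylsilane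
Product: 6 ethyl 4-[(tert-butyldimethylsilyl)oxy]-2-(diethoxyphosphoryl)butanoate
Conditions: NaH, THF–DMF, 0 °C to 60 °C
Reagents that add atoms: none
Why: SN2 C-alkylation of the sodium phosphonoacetate carbanion by the primary iodide should give the α-substituted phosphonate that carries C8, C9, C10 and C14.

Step 4
Reactants: 6 ethyl 4-[(tert-butyldimethylsilyl)oxy]-2-(diethoxyphosphoryl)butanoate; 3 4-methylidenehex-5-enal
Product: 7 ethyl (2E)-2-{2-[(tert-butyldimethylsilyl)oxy]ethyl}-6-methylideneocta-2,7-dienoate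
Conditions: NaH, THF, 0 °C to rt
Reagents that add atoms: none
Why: Horner–Wadsworth–Emmons olefination of an α-alkyl phosphonoacetate should place the ester trans to the C2 chain (the ring-cis C1=C10 geometry of the target), with any minor isomer removed by chromatography.

Step 5
Reactants: 7 ethyl (2E)-2-{2-[(tert-butyldimethylsilyl)oxy]ethyl}-6-methylideneocta-2,7-dienoate
Product: 8 (2E)-2-{2-[(tert-butyldimethylsilyl)oxy]ethyl}-6-methylideneocta-2,7-dien-1-ol
Conditions: i-Bu2AlH, CH2Cl2, −78 °C; aq. KNaC4H4O6 work-up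
Reagents that add atoms: none
Why: 1,2-reduction of the enoate by the aluminium hydride should give the C14 allylic alcohol with the alkene geometry and the silyl ether untouched.

Step 6
Reactants: 8 (2E)-2-{2-[(tert-butyldimethylsilyl)oxy]ethyl}-6-methylideneocta-2,7-dien-1-ol
Product: 9 (2E)-1-[(tert-butyldiphenylsilyl)oxy]-2-{2-[(tert-butyldimethylsilyl)oxy]ethyl}-6-methylideneocta-2,7-diene
Conditions: TBDPSCl, imidazole, CH2Cl2, rt
Reagents that add atoms: TBDPSCl, CC(C)(C)[Si](Cl)(c1ccccc1)c1ccccc1
Why: Silylation of the primary allylic alcohol gives an acid-stable ether that keeps C14 at the alcohol level until step 14.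

Step 7
Reactants: 9 (2E)-1-[(tert-butyldiphenylsilyl)oxy]-2-{2-[(tert-butyldimethylsilyl)oxy]ethyl}-6-methylideneocta-2,7-diene
Product: 10 (3E)-3-{[(tert-butyldiphenylsilyl)oxy]methyl}-7-methylidenenona-3,8-dien-1-ol
Conditions: PPTS (cat.), MeOH, rt
Reagents that add atoms: none
Why: Acid-catalysed methanolysis should remove the primary tert-butyldimethylsilyl ether selectively over the tert-butyldiphenylsilyl ether and leave the diene intact.

Step 8
Reactants: 10 (3E)-3-{[(tert-butyldiphenylsilyl)oxy]methyl}-7-methylidenenona-3,8-dien-1-ol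
Product: 11 (3E)-3-{[(tert-butyldiphenylsilyl)oxy]methyl}-7-methylidenenona-3,8-dienal
Conditions: Dess–Martin periodinane, NaHCO3, CH2Cl2, 0 °C; used at once
Reagents that add atoms: none
Why: Buffered Dess–Martin oxidation gives the β,γ-unsaturated C8 aldehyde under neutral conditions, and immediate use avoids migration of the C1=C10 double bond into conjugation.

Step 9
Reactants: 12 acryloyl chloride; 13 2-(trimethylsilyl)ethanol
Product: 14 2-(trimethylsilyl)ethyl acrylate
Conditions: Et3N, CH2Cl2, 0 °C
Reagents that add atoms: none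
Why: Acylation of the alcohol by the acid chloride gives an acrylate whose ester can later be removed by fluoride without acid or base.

Step 10
Reactants: 14 2-(trimethylsilyl)ethyl acrylate; 15 acrolein
Product: 16 2-(trimethylsilyl)ethyl 3-hydroxy-2-methylidenepent-4-enoate (racemic)
Conditions: DABCO, 1,4-dioxane–H2O, 0 °C to rt
Reagents that add atoms: none
Why: Morita–Baylis–Hillman reaction joins the acrylate α-carbon (C11) to the aldehyde carbon (C7), and the stereocentre formed is removed in step 11.

Step 11
Reactants: 16 2-(trimethylsilyl)ethyl 3-hydroxy-2-methylidenepent-4-enoate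
Product: 17 2-(trimethylsilyl)ethyl (2Z)-2-(bromomethyl)penta-2,4-dienoate
Conditions: NBS, Me2S, CH2Cl2, 0 °C to rt
Reagents that add atoms: N-bromosuccinimide, BrN1C(=O)CCC1=O
Why: Bromide displaces the alkoxysulfonium group with allylic transposition (SN2') and should give the conjugated, thermodynamically preferred (Z)-allylic bromide with the vinyl group cis to CH2Br.

Step 12
Reactants: 11 (3E)-3-{[(tert-butyldiphenylsilyl)oxy]methyl}-7-methylidenenona-3,8-dienal; 17 2-(trimethylsilyl)ethyl (2Z)-2-(bromomethyl)penta-2,4-dienoate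
Product: 19 2-(trimethylsilyl)ethyl (3R,4R,6E)-6-{[(tert-butyldiphenylsilyl)oxy]methyl}-3-ethenyl-4-hydroxy-2,10-dimethylidenedodeca-6,11-dienoate, via trimethylsilyl ether 18 (not isolated)
Conditions: CrCl2 (10 mol%), (S,S)-1,8-bis(4-isopropyl-4,5-dihydrooxazol-2-yl)-3,6-diphenyl-9H-carbazole (12 mol%), Mn powder, Me3SiCl, i-Pr2NEt, THF, rt; then citric acid, MeOH, 0 °C
Reagents that add atoms: chlorotrimethylsilane, C[Si](C)(C)Cl (its silyl group is in 18 only)
Why: In this catalytic asymmetric Nozaki–Hiyama–Kishi 2-(alkoxycarbonyl)allylation the allylchromium species should add through C7 in a closed chair transition state, so the (Z)-reagent gives the syn adduct (7R,8R), the ligand selects the si face of the aldehyde, and silyl trapping of the alkoxide prevents lactonisation onto the ester.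

Step 13
Reactants: 19 2-(trimethylsilyl)ethyl (3R,4R,6E)-6-{[(tert-butyldiphenylsilyl)oxy]methyl}-3-ethenyl-4-hydroxy-2,10-dimethylidenedodeca-6,11-dienoate
Product: 20 2-(trimethylsilyl)ethyl (3R,4R,6E)-6-{[(tert-butyldiphenylsilyl)oxy]methyl}-3-ethenyl-2,10-dimethylidene-4-[(3-methylbutanoyl)oxy]dodeca-6,11-dienoate
Conditions: isovaleric anhydride, DMAP, Et3N, CH2Cl2, 0 °C to rt
Reagents that add atoms: isovaleric anhydride, CC(C)CC(=O)OC(=O)CC(C)C
Why: DMAP-catalysed acylation installs the C8 ester of the target with retention and removes the hydroxyl that could lactonise.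

Step 14
Reactants: 20 2-(trimethylsilyl)ethyl (3R,4R,6E)-6-{[(tert-butyldiphenylsilyl)oxy]methyl}-3-ethenyl-2,10-dimethylidene-4-[(3-methylbutanoyl)oxy]dodeca-6,11-dienoate
Product: 21 (3R,4R,6E)-3-ethenyl-6-(hydroxymethyl)-2,10-dimethylidene-4-[(3-methylbutanoyl)oxy]dodeca-6,11-dienoic acid
Conditions: Bu4NF, THF, 0 °C to rt; aq. NH4Cl
Reagents that add atoms: none
Why: Fluoride cleaves the silyl ether and fragments the 2-(trimethylsilyl)ethyl ester in one operation, while the isovalerate and the skipped diene at C7 (not activated by the carbonyl) should survive.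

Step 15
Reactants: 21 (3R,4R,6E)-3-ethenyl-6-(hydroxymethyl)-2,10-dimethylidene-4-[(3-methylbutanoyl)oxy]dodeca-6,11-dienoic acid
Product: 22 (3R,4R,6E)-3-ethenyl-6-formyl-2,10-dimethylidene-4-[(3-methylbutanoyl)oxy]dodeca-6,11-dienoic acid
Conditions: Dess–Martin periodinane, NaHCO3, CH2Cl2, 0 °C to rt; acidify to pH 4
Reagents that add atoms: none
Why: Dess–Martin oxidation of the only alcohol gives the C14 enal of the target, which also makes C1=C10 electron-poor before the metathesis.

Step 16
Reactants: 22 (3R,4R,6E)-3-ethenyl-6-formyl-2,10-dimethylidene-4-[(3-methylbutanoyl)oxy]dodeca-6,11-dienoic acid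
Product: 23 2-[(1R,2R,4E,9Z)-4-formyl-8-methylidene-2-[(3-methylbutanoyl)oxy]cyclodeca-4,9-dien-1-yl]prop-2-enoic acid
Conditions: second-generation Grubbs catalyst (10 mol%), toluene (high dilution), 60 °C
Reagents that add atoms: none
Why: Ring-closing olefin metathesis of the C6 vinyl group with the terminal vinyl of the diene should give a nearly strain-free (Z,Z)-cyclodeca-1,6-diene ring with the (5Z) geometry a ten-membered ring accepts, while trisubstitution and conjugation with the aldehyde shield C1=C10 from cyclopentene-forming metathesis.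

Step 17
Reactants: 23 2-[(1R,2R,4E,9Z)-4-formyl-8-methylidene-2-[(3-methylbutanoyl)oxy]cyclodeca-4,9-dien-1-yl]prop-2-enoic acid
Product: 25 (1(10)E,4E,6R,7R,8R)-15-acetoxy-8-[(3-methylbutanoyl)oxy]-14-oxogermacra-1(10),4,11(13)-trien-12,6-olide, via allylpalladium acetate 24 (not isolated)
Conditions: Pd(OAc)2 (10 mol%), p-benzoquinone (2 equiv), LiOAc, acetone–AcOH (4:1), rt
Reagents that add atoms: acetic acid, CC(=O)O
Why: Divalent palladium coordinates the C6=C5–C4=C15 diene (the only electron-rich π system, the enal and acrylate alkenes being electron-poor), the C12 carboxylate attacks C6 on the face opposite the metal to give the π-allyl complex 24 over C5–C4–C15, acetate attacks the CH2 terminus C15, and benzoquinone reoxidises the zerovalent palladium released. The closest known reaction type is the palladium-catalysed intramolecular 1,4-acyloxylactonisation (1,4-dioxygenation) of conjugated dienoic acids. The γ-lactone ring (O–C6–C7–C11–C12) closes in the 5-exo-trig mode, whereas closure at C15 would need an eight-membered ring. The new stereocentre C6 is controlled by C7: in the reactive conformer H7 eclipses the C5=C6 bond (allylic 1,3-strain against C4), C8 points away and the carboxyl-bearing C11 stands over one face, which leads to the trans-fused lactone (6R). The step needs 1,4- over 1,2-addition and the ring-cis C4=C5 geometry: acetate prefers the primary terminus C15, and with the (5Z) ring alkene only the allyl isomer with C6 cis to C3 avoids pushing C15 against C7, syn–anti interconversion of the allyl complex correcting the other isomer. The same clash keeps the diene out of the s-cis form and should suppress Diels–Alder addition to benzoquinone.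

Step 18
Reactants: 25 (1(10)E,4E,6R,7R,8R)-15-acetoxy-8-[(3-methylbutanoyl)oxy]-14-oxogermacra-1(10),4,11(13)-trien-12,6-olide
Product: 26 (1(10)E,4E,6R,7R,8R)-15-hydroxy-8-[(3-methylbutanoyl)oxy]-14-oxogermacra-1(10),4,11(13)-trien-12,6-olide (target)
Conditions: immobilised Candida antarctica lipase B, KH2PO4–K2HPO4 buffer pH 7–acetone, 30 °C
Reagents that add atoms: none
Why: Lipase-catalysed ester hydrolysis should cleave the unhindered primary allylic acetate and spare the hindered secondary isovalerate, the lactone, the enal and the α-methylene group, which a basic methanolysis would endanger.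

**Compound list**

1 | myrcene (7-methyl-3-methylideneocta-1,6-diene) | C=CC(=C)CCC=C(C)C | starting material
2 | 6,7-epoxymyrcene, racemic (2,2-dimethyl-3-(3-methylidenepent-4-en-1-yl)oxirane) | CC1(C)OC1CCC(=C)C=C | intermediate
3 | 4-methylidenehex-5-enal (C1–C5 and C15) | O=CCCC(=C)C=C | intermediate
4 | triethyl phosphonoacetate | CCOC(=O)CP(=O)(OCC)OCC | starting material
5 | tert-butyl(2-iodoethoxy)dimethylsilane | CC(C)(C)[Si](C)(C)OCCI | starting material
6 | ethyl 4-[(tert-butyldimethylsilyl)oxy]-2-(diethoxyphosphoryl)butanoate | CCOC(=O)C(CCO[Si](C)(C)C(C)(C)C)P(=O)(OCC)OCC | intermediate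
7 | ethyl (2E)-2-{2-[(tert-butyldimethylsilyl)oxy]ethyl}-6-methylideneocta-2,7-dienoate | CCOC(=O)/C(CCO[Si](C)(C)C(C)(C)C)=C/CCC(=C)C=C | intermediate
8 | (2E)-2-{2-[(tert-butyldimethylsilyl)oxy]ethyl}-6-methylideneocta-2,7-dien-1-ol | OC/C(CCO[Si](C)(C)C(C)(C)C)=C/CCC(=C)C=C | intermediate
9 | (2E)-1-[(tert-butyldiphenylsilyl)oxy]-2-{2-[(tert-butyldimethylsilyl)oxy]ethyl}-6-methylideneocta-2,7-diene | CC(C)(C)[Si](OC/C(CCO[Si](C)(C)C(C)(C)C)=C/CCC(=C)C=C)(c1ccccc1)c1ccccc1 | intermediate
10 | (3E)-3-{[(tert-butyldiphenylsilyl)oxy]methyl}-7-methylidenenona-3,8-dien-1-ol | OCC/C(CO[Si](C(C)(C)C)(c1ccccc1)c1ccccc1)=C\CCC(=C)C=C | intermediate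
11 | (3E)-3-{[(tert-butyldiphenylsilyl)oxy]methyl}-7-methylidenenona-3,8-dienal | O=CC/C(CO[Si](C(C)(C)C)(c1ccccc1)c1ccccc1)=C\CCC(=C)C=C | intermediate
12 | acryloyl chloride | C=CC(=O)Cl | starting material
13 | 2-(trimethylsilyl)ethanol | C[Si](C)(C)CCO | starting material
14 | 2-(trimethylsilyl)ethyl acrylate | C=CC(=O)OCC[Si](C)(C)C | intermediate
15 | acrolein | C=CC=O | starting material
16 | 2-(trimethylsilyl)ethyl 3-hydroxy-2-methylidenepent-4-enoate (racemic) | C=CC(O)C(=C)C(=O)OCC[Si](C)(C)C | intermediate
17 | 2-(trimethylsilyl)ethyl (2Z)-2-(bromomethyl)penta-2,4-dienoate | BrC/C(C(=O)OCC[Si](C)(C)C)=C\C=C | intermediate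
18 | trimethylsilyl ether of 19 (O-silylated allylation adduct) | C=CC(=C)CC/C=C(/CO[Si](C(C)(C)C)(c1ccccc1)c1ccccc1)C[C@@H](O[Si](C)(C)C)[C@@H](C(=C)C(=O)OCC[Si](C)(C)C)C=C | intermediate
19 | 2-(trimethylsilyl)ethyl (3R,4R,6E)-6-{[(tert-butyldiphenylsilyl)oxy]methyl}-3-ethenyl-4-hydroxy-2,10-dimethylidenedodeca-6,11-dienoate ((7R,8R) in germacrane numbering) | C=CC(=C)CC/C=C(/CO[Si](C(C)(C)C)(c1ccccc1)c1ccccc1)C[C@@H](O)[C@@H](C(=C)C(=O)OCC[Si](C)(C)C)C=C | intermediate
20 | 2-(trimethylsilyl)ethyl (3R,4R,6E)-6-{[(tert-butyldiphenylsilyl)oxy]methyl}-3-ethenyl-2,10-dimethylidene-4-[(3-methylbutanoyl)oxy]dodeca-6,11-dienoate | C=CC(=C)CC/C=C(/CO[Si](C(C)(C)C)(c1ccccc1)c1ccccc1)C[C@@H](OC(=O)CC(C)C)[C@@H](C(=C)C(=O)OCC[Si](C)(C)C)C=C | intermediate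
21 | (3R,4R,6E)-3-ethenyl-6-(hydroxymethyl)-2,10-dimethylidene-4-[(3-methylbutanoyl)oxy]dodeca-6,11-dienoic acid | C=CC(=C)CC/C=C(/CO)C[C@@H](OC(=O)CC(C)C)[C@@H](C(=C)C(=O)O)C=C | intermediate
22 | (3R,4R,6E)-3-ethenyl-6-formyl-2,10-dimethylidene-4-[(3-methylbutanoyl)oxy]dodeca-6,11-dienoic acid | C=CC(=C)CC/C=C(/C=O)C[C@@H](OC(=O)CC(C)C)[C@@H](C(=C)C(=O)O)C=C | intermediate
23 | 2-[(1R,2R,4E,9Z)-4-formyl-8-methylidene-2-[(3-methylbutanoyl)oxy]cyclodeca-4,9-dien-1-yl]prop-2-enoic acid (ring diene C6=C5–C4=C15, free C12 acid) | C=C1/C=C\[C@H](C(=C)C(=O)O)[C@H](OC(=O)CC(C)C)C/C(C=O)=C\CC1 | intermediate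
24 | allylpalladium acetate over C5–C4–C15 of the 6,12-lactone (drawn as its C15 σ-form) | C=C1C(=O)O[C@@H]2/C=C(/C[Pd]OC(C)=O)CC/C=C(/C=O)C[C@@H](OC(=O)CC(C)C)[C@@H]12 | intermediate
25 | (1(10)E,4E,6R,7R,8R)-15-acetoxy-8-[(3-methylbutanoyl)oxy]-14-oxogermacra-1(10),4,11(13)-trien-12,6-olide | C=C1C(=O)O[C@@H]2/C=C(/COC(C)=O)CC/C=C(/C=O)C[C@@H](OC(=O)CC(C)C)[C@@H]12 | intermediate
26 | (1(10)E,4E,6R,7R,8R)-15-hydroxy-8-[(3-methylbutanoyl)oxy]-14-oxogermacra-1(10),4,11(13)-trien-12,6-olide | C=C1C(=O)O[C@@H]2/C=C(/CO)CC/C=C(/C=O)C[C@@H](OC(=O)CC(C)C)[C@@H]12 | target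

**Count**

Total steps: 18. Longest linear sequence: 14 steps (steps 1, 2, 4–8, 12–18, from myrcene).

**Steps most likely to fail**

Step 17. The carboxylate may attack the wrong face of the diene (cis-lactone), the anti allyl complex may lead to the ring-trans C4=C5 isomer, acetate may add 1,2 instead of 1,4, or the diene may be consumed by cycloaddition with benzoquinone. The fallback forms the same O–C6 bond with electrophilic selenium and sets out from 23. Phenylselenolactonisation (PhSeCl, CH2Cl2, −78 °C) should give the trans-lactone with anti addition across C5=C6, the 5-(phenylselanyl) lactone F1. Oxidation (H2O2, pyridine, 0 °C) gives the allylic selenoxide F2, whose [2,3]-sigmatropic rearrangement moves the double bond to C4=C5 and the oxygen to C15 in the selenenate F3. Hydrolysis of F3 on work-up gives the free C15 alcohol, so the fallback comes back to the route at 26 and step 18 is not needed.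

Step 16. Oligomerisation may win over medium-ring closure, metathesis may occur at the internal alkene of the diene, or the C6 carbene may attack C1=C10 and expel a cyclopentene. The fallback closes the ring on a lactone template, sets out from 19 and comes back at 23. Acid-catalysed lactonisation of 19 (camphorsulfonic acid, CH2Cl2) gives the cis-8,12-lactone silyl ether F4, in which the C6 vinyl group and the C9 chain are held cis on a five-membered ring. Bu4NF gives the C14 alcohol F5, and Dess–Martin oxidation the enal lactone F6. Ring-closing metathesis of F6 should then give the cis-fused bicyclic lactone F7. Saponification (LiOH, THF–H2O, 0 °C) gives the lithium hydroxy carboxylate F8, which is O-alkylated with allyl bromide (DMF) to the hydroxy allyl ester F9. Acylation with isovaleric anhydride and DMAP gives the isovalerate allyl ester F10, and Pd(PPh3)4 (zerovalent palladium) with morpholine removes the allyl group to give 23.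

Step 12. The pentadienyl chromium species may add through its ε-carbon, the ligand may give insufficient facial control, the adduct may lactonise, or the β,γ-unsaturated aldehyde may isomerise. The fallback gives up catalyst control and resolves instead; it sets out from 11 and 17 and comes back at 19. An indium-mediated Barbier allylation (indium powder, THF–H2O, rt) should give the syn adduct as the racemate, that is 19 together with its (7S,8S)-enantiomer F11. The two are separated by preparative chromatography on a chiral stationary phase, and 19 goes on to step 13.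

**Further compounds**

F1 | step 17 | 5-(phenylselanyl) trans-6,12-lactone from selenolactonisation of 23 | C=C1C(=O)O[C@@H]2[C@@H]([Se]c3ccccc3)C(=C)CC/C=C(/C=O)C[C@@H](OC(=O)CC(C)C)[C@@H]12
F2 | step 17 | allylic selenoxide of F1 | C=C1C(=O)O[C@@H]2[C@@H]([Se](=O)c3ccccc3)C(=C)CC/C=C(/C=O)C[C@@H](OC(=O)CC(C)C)[C@@H]12
F3 | step 17 | C15 phenylselenenate of the target | C=C1C(=O)O[C@@H]2/C=C(/CO[Se]c3ccccc3)CC/C=C(/C=O)C[C@@H](OC(=O)CC(C)C)[C@@H]12
F4 | step 16 | cis-8,12-lactone of 19 with C14 tert-butyldiphenylsilyl ether | C=CC(=C)CC/C=C(/CO[Si](C(C)(C)C)(c1ccccc1)c1ccccc1)C[C@H]2OC(=O)C(=C)[C@H]2C=C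
F5 | step 16 | cis-8,12-lactone with free C14 alcohol | C=CC(=C)CC/C=C(/CO)C[C@H]1OC(=O)C(=C)[C@H]1C=C
F6 | step 16 | cis-8,12-lactone with C14 aldehyde | C=CC(=C)CC/C=C(/C=O)C[C@H]1OC(=O)C(=C)[C@H]1C=C
F7 | step 16 | cis-fused bicyclic 8,12-lactone with ring diene C6=C5–C4=C15 | C=C1/C=C\[C@@H]2C(=C)C(=O)O[C@@H]2C/C(C=O)=C\CC1
F8 | step 16 | lithium salt of the ring-opened C8 hydroxy acid | [Li+].C=C1/C=C\[C@H](C(=C)C(=O)[O-])[C@H](O)C/C(C=O)=C\CC1
F9 | step 16 | allyl ester of the C8 hydroxy acid | C=C1/C=C\[C@H](C(=C)C(=O)OCC=C)[C@H](O)C/C(C=O)=C\CC1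
F10 | step 16 | allyl ester of 23 | C=C1/C=C\[C@H](C(=C)C(=O)OCC=C)[C@H](OC(=O)CC(C)C)C/C(C=O)=C\CC1
F11 | step 12 | (7S,8S)-enantiomer of 19 | C=CC(=C)CC/C=C(/CO[Si](C(C)(C)C)(c1ccccc1)c1ccccc1)C[C@H](O)[C@H](C(=C)C(=O)OCC[Si](C)(C)C)C=C
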